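**Retrosynthetic overview** (locants follow the target SMILES: ring C1 CH–O-angelate, C2 =CH, C3 =C–CH3, C4 CH–OAc, C5 CH2, C6 CH–side chain; side chain C7 CH–CH3, C8 CH2, C9 CH–OAc, C10=C11)
1. Target 14 ⇒ acetylation of hydroxy angelate 13 ⇒ C1–O bond by palladium-catalysed cis-1,4 opening of vinyl epoxide 11 with angelic acid ⇒ C3/C4–O bonds by face-selective epoxidation of diene 10.
2. Diene 10 ⇒ enone 8 (dienyl triflate, methyl coupling) ⇒ acetoxy aldehyde 5 + but-3-en-2-one (organocatalytic Robinson-type annulation; the only carbocycle).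
3. Aldehyde 5 ⇒ lactone 2 (Weinreb opening, acetylation, reduction) ⇒ (R)-citronellic acid 1 by a new allylic C–H lactonisation that makes the C9–O bond and sets C9.
4. Ring order: temporary δ-lactone (step 1, opened in step 2) → cyclohexene (step 4) → temporary oxirane (step 6, opened in step 7).

Assumption: (R)-citronellic acid, but-3-en-2-one, angelic acid, (S)-2-[methoxy(diphenyl)methyl]pyrrolidine and the D-fructose-derived Shi ketone are bought; with C1→C6 drawn clockwise, the side chain is up and both ring oxygens are down ("lower face").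

**Route**

Step 1
Reactants: 1 (R)-citronellic acid, (3R)-3,7-dimethyloct-6-enoic acid
Product: 2 (4R,6R)-4-methyl-6-(2-methylprop-1-en-1-yl)oxan-2-one (cis-lactone)
Conditions: Pd(OAc)2 (10 mol%), 1,2-bis(phenylsulfinyl)ethane (10 mol%), 2,6-dimethyl-1,4-benzoquinone (1.5 equiv), iPr2NEt (0.3 equiv), 1,4-dioxane, 45 °C
Reagents that add atoms: none
Why: Proposed new method: a carboxylate-directed allylic C–H lactonisation of a prenyl-type trisubstituted olefin under electrophilic divalent palladium/sulfoxide catalysis, in which the palladium-bound substrate carboxylate can reach only the C–H bond at the internal allylic CH2 (seven-membered concerted metalation–deprotonation) and not the methyl C–H bonds, the resulting 1-alkyl-3,3-dimethyl-π-allyl complex undergoes quinone-promoted C–O bond formation at its less substituted terminus (six-membered lactone with the trisubstituted olefin kept; the alternative is an eight-membered ring at a tertiary carbon), and, because the allyl faces interconvert by π–σ–π at the gem-dimethyl terminus, the new centre is set through a chair transition state with 4-methyl and 6-alkenyl both equatorial (cis, 6R, the same 1,3-cis preference as in the acid cyclisation to cis-rose oxide); the closest known reaction type is Pd(OAc)2/bis-sulfoxide allylic C–H esterification and macrolactonisation of terminal olefins.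

Step 2
Reactants: 2 (4R,6R)-4-methyl-6-(2-methylprop-1-en-1-yl)oxan-2-one
Product: 4 (3R,5R)-5-acetoxy-N-methoxy-N,3,7-trimethyloct-6-enamide, via hydroxy Weinreb amide 3 (not isolated)
Conditions: MeNH(OMe)·HCl, iPrMgCl, THF, −20 °C; then Ac2O, DMAP (cat.), −20 °C → rt
Reagents that add atoms: N,O-dimethylhydroxylamine hydrochloride (CNOC.Cl); acetic anhydride (CC(=O)OC(C)=O)
Why: Weinreb aminolysis of the lactone at the acyl carbon (the C9–O bond and its configuration are untouched) followed by acetylation of the magnesium alkoxide in the same flask, which prevents relactonisation.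

Step 3
Reactants: 4 (3R,5R)-5-acetoxy-N-methoxy-N,3,7-trimethyloct-6-enamide
Product: 5 (3R,5R)-5-acetoxy-3,7-dimethyloct-6-enal
Conditions: Cp2Zr(H)Cl (1.5 equiv), THF, rt, 20 min; aq. NaHCO3 work-up
Reagents that add atoms: none
Why: Chemoselective reduction of the Weinreb amide to the aldehyde with Cp2Zr(H)Cl (Schwartz reagent), which is much faster than attack on the acetate or the hindered trisubstituted olefin.

Step 4
Reactants: 5 (3R,5R)-5-acetoxy-3,7-dimethyloct-6-enal; 6 but-3-en-2-one (methyl vinyl ketone)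
Product: 8 (4R,6R)-2-methyl-6-[(1S)-4-oxocyclohex-2-en-1-yl]hept-2-en-4-yl acetate, via keto aldehyde Michael adduct 7 (not isolated)
Conditions: (S)-2-[methoxy(diphenyl)methyl]pyrrolidine (10 mol%), ethyl 3,4-dihydroxybenzoate (20 mol%), neat, 4 °C; then Bn2NH·CF3CO2H, toluene, 50 °C
Reagents that add atoms: none
Why: Organocatalytic Robinson-type annulation, in which the enone adds to the (E)-enamine face away from the methoxydiphenylmethyl group of the (S)-catalyst (sets C6 as S under catalyst control) and an amine-salt intramolecular aldol condensation, mild enough for the acetate, closes the cyclohexenone.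

Step 5
Reactants: 8 (4R,6R)-2-methyl-6-[(1S)-4-oxocyclohex-2-en-1-yl]hept-2-en-4-yl acetate
Product: 10 (4R,6R)-2-methyl-6-[(1S)-4-methylcyclohexa-2,4-dien-1-yl]hept-2-en-4-yl acetate, via dienyl triflate 9 (not isolated)
Conditions: KN(SiMe3)2 (1.05 equiv), THF, −78 °C; PhNTf2, −78 → 0 °C; then Fe(acac)3 (5 mol%), NMP, MeMgBr, −30 °C
Reagents that add atoms: methylmagnesium bromide (C[Mg]Br); N-phenylbis(trifluoromethanesulfonimide) (O=S(=O)(N(c1ccccc1)S(=O)(=O)C(F)(F)F)C(F)(F)F)
Why: Kinetic deprotonation at the CH2 next to the carbonyl gives the cross-conjugated dienolate, O-triflation with PhNTf2 fixes the 1,3-diene as triflate 9, and an iron-catalysed Kumada-type coupling then replaces the triflate group by the methyl of MeMgBr regiospecifically without touching C6.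

Step 6
Reactants: 10 (4R,6R)-2-methyl-6-[(1S)-4-methylcyclohexa-2,4-dien-1-yl]hept-2-en-4-yl acetate
Product: 11 (4R,6R)-2-methyl-6-[(1S,4S,6R)-1-methyl-7-oxabicyclo[4.1.0]hept-2-en-4-yl]hept-2-en-4-yl acetate (oxirane on C3/C4, on the face opposite the side chain)
Conditions: Shi ketone (1,2:4,5-di-O-isopropylidene-β-D-erythro-2,3-hexodiulo-2,6-pyranose, 30 mol%), Oxone (2KHSO5·KHSO4·K2SO4, 1.1 equiv KHSO5), K2CO3, nBu4NHSO4, MeCN/CH2(OMe)2/aq. Na2B4O7 buffer (pH 10.5), −5 °C
Reagents that add atoms: potassium peroxymonosulfate ([K+].[O-]S(=O)(=O)OO)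
Why: Shi asymmetric epoxidation of the more electron-rich trisubstituted diene olefin, whose spiro transition state (same olefin template as 1-phenylcyclohexene giving the R,R oxide) delivers oxygen to the lower face, matched with the substrate's preference for attack anti to the side chain, while the allylic acetate deactivates the C10=C11 olefin.

Step 7
Reactants: 11 (4R,6R)-2-methyl-6-[(1S,4S,6R)-1-methyl-7-oxabicyclo[4.1.0]hept-2-en-4-yl]hept-2-en-4-yl acetate; 12 angelic acid, (2Z)-2-methylbut-2-enoic acid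
Product: 13 (1S,4R,6S)-6-[(2R,4R)-4-acetoxy-6-methylhept-5-en-2-yl]-4-hydroxy-3-methylcyclohex-2-en-1-yl (2Z)-2-methylbut-2-enoate
Conditions: Pd(PPh3)4 (2 mol%), THF, 0 °C, 20 min
Reagents that add atoms: none
Why: Tsuji–Trost-type cis-1,4 opening of the vinyl epoxide, in which zerovalent palladium ionises the allylic C3–O bond with inversion (much faster than the hindered side-chain allylic acetate) and angelate attacks the less substituted allyl terminus C1 anti to palladium, so the C1–O bond forms cis to the C4 hydroxyl and the two ring oxygens are differentiated by the mechanism.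

Step 8
Reactants: 13 (1S,4R,6S)-6-[(2R,4R)-4-acetoxy-6-methylhept-5-en-2-yl]-4-hydroxy-3-methylcyclohex-2-en-1-yl (2Z)-2-methylbut-2-enoate
Product: 14 (1S,4R,6S)-4-acetoxy-6-[(2R,4R)-4-acetoxy-6-methylhept-5-en-2-yl]-3-methylcyclohex-2-en-1-yl (2Z)-2-methylbut-2-enoate (target)
Conditions: Ac2O, pyridine, DMAP (cat.), CH2Cl2, 0 °C → rt
Reagents that add atoms: acetic anhydride (CC(=O)OC(C)=O)
Why: DMAP-catalysed acetylation of the one remaining alcohol under conditions that leave the (Z)-angelate and all stereocentres unchanged.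

**Compound list**
1 | (R)-citronellic acid, (3R)-3,7-dimethyloct-6-enoic acid | C[C@H](CCC=C(C)C)CC(=O)O | starting material
2 | (4R,6R)-4-methyl-6-(2-methylprop-1-en-1-yl)oxan-2-one | O=C1C[C@H](C)C[C@H](C=C(C)C)O1 | intermediate
3 | (3R,5R)-5-hydroxy-N-methoxy-N,3,7-trimethyloct-6-enamide (as its magnesium alkoxide in the flask) | CON(C)C(=O)C[C@H](C)C[C@H](C=C(C)C)O | intermediate
4 | (3R,5R)-5-acetoxy-N-methoxy-N,3,7-trimethyloct-6-enamide | CON(C)C(=O)C[C@H](C)C[C@H](C=C(C)C)OC(C)=O | intermediate
5 | (3R,5R)-5-acetoxy-3,7-dimethyloct-6-enal | O=CC[C@H](C)C[C@H](C=C(C)C)OC(C)=O | intermediate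
6 | but-3-en-2-one (methyl vinyl ketone) | CC(=O)C=C | starting material
7 | (2S,3R,5R)-5-acetoxy-3,7-dimethyl-2-(3-oxobutyl)oct-6-enal | O=C[C@@H](CCC(C)=O)[C@H](C)C[C@H](C=C(C)C)OC(C)=O | intermediate
8 | (4R,6R)-2-methyl-6-[(1S)-4-oxocyclohex-2-en-1-yl]hept-2-en-4-yl acetate | O=C1C=C[C@@H](CC1)[C@H](C)C[C@H](C=C(C)C)OC(C)=O | intermediate
9 | (4S)-4-[(2R,4R)-4-acetoxy-6-methylhept-5-en-2-yl]cyclohexa-1,5-dien-1-yl trifluoromethanesulfonate | FC(F)(F)S(=O)(=O)OC1=CC[C@H](C=C1)[C@H](C)C[C@H](C=C(C)C)OC(C)=O | intermediate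
10 | (4R,6R)-2-methyl-6-[(1S)-4-methylcyclohexa-2,4-dien-1-yl]hept-2-en-4-yl acetate | CC1=CC[C@H](C=C1)[C@H](C)C[C@H](C=C(C)C)OC(C)=O | intermediate
11 | (4R,6R)-2-methyl-6-[(1S,4S,6R)-1-methyl-7-oxabicyclo[4.1.0]hept-2-en-4-yl]hept-2-en-4-yl acetate | C[C@@]12O[C@@H]1C[C@H](C=C2)[C@H](C)C[C@H](C=C(C)C)OC(C)=O | intermediate
12 | angelic acid, (2Z)-2-methylbut-2-enoic acid | C/C=C(/C)C(=O)O | starting material
13 | (1S,4R,6S)-6-[(2R,4R)-4-acetoxy-6-methylhept-5-en-2-yl]-4-hydroxy-3-methylcyclohex-2-en-1-yl (2Z)-2-methylbut-2-enoate | C/C=C(/C)C(=O)O[C@@H]1C=C(C)[C@H](O)C[C@H]1[C@H](C)C[C@H](C=C(C)C)OC(C)=O | intermediate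
14 | (1S,4R,6S)-4-acetoxy-6-[(2R,4R)-4-acetoxy-6-methylhept-5-en-2-yl]-3-methylcyclohex-2-en-1-yl (2Z)-2-methylbut-2-enoate | C/C=C(/C)C(=O)O[C@@H]1C=C(C)[C@H](OC(C)=O)C[C@H]1[C@H](C)C[C@H](C=C(C)C)OC(C)=O | target

**Count and risks**
Total step count: 8. Longest linear sequence: 8 steps (1 → 14; 6 and 12 are bought).

Step 1 (the proposed new lactonisation) is the most likely to fail, through C–H cleavage at a methyl group or poor turnover. Fallback with known chemistry, setting out from 1 and coming back at 2: add benzeneselenenic acid made in the flask (PhSeSePh, H2O2, CH2Cl2) across the olefin to give the Markovnikov hydroxy selenide (3R)-7-hydroxy-3,7-dimethyl-6-(phenylselanyl)octanoic acid F1. Oxidise it with more H2O2 so that the selenoxide eliminates away from the carbinol to the tertiary allylic alcohol (3R,5E)-7-hydroxy-3,7-dimethyloct-5-enoic acid F2. Then close F2 with catalytic camphorsulfonic acid (CH2Cl2, 0 °C), the allyl-cation cyclisation used for rose oxide, which should favour the cis-lactone 2 under equilibrating conditions.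

Step 5 carries the risk of running enolisation, triflation and Grignard coupling in one flask beside an acetate. Fallback setting out from 8 and coming back at 10: 1,2-addition of MeCeCl2 (MeLi, CeCl3, THF, −78 °C) to the ketone gives, as a mixture of carbinol epimers, the tertiary allylic alcohol (4R,6R)-6-[(1S)-4-hydroxy-4-methylcyclohex-2-en-1-yl]-2-methylhept-2-en-4-yl acetate F3. Dehydration of F3 with the Burgess reagent (methyl N-(triethylammoniosulfonyl)carbamate, toluene, 50 °C) gives 10 together with some exocyclic-methylene isomer, which is removed on AgNO3-impregnated silica.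

Step 6 carries three risks: chemoselectivity against the side-chain olefin, face selectivity, and an acid-labile vinyl epoxide that can aromatise. Fallback setting out from 10 and coming back at 14, which also by-passes step 7:
- Singlet-oxygen [4+2] cycloaddition (O2, hν, tetraphenylporphyrin, CH2Cl2, −78 °C) on the face opposite the side chain gives the 2,3-dioxabicyclo[2.2.2]oct-5-ene endoperoxide F4.
- Thiourea in MeOH reduces it to the cis-diol (4R,6R)-6-[(1S,2S,5R)-2,5-dihydroxy-4-methylcyclohex-3-en-1-yl]-2-methylhept-2-en-4-yl acetate F5.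
- MnO2 (CH2Cl2) oxidises selectively the C1 carbinol, whose C–H is pseudoaxial and aligned with the olefin, to the hydroxy enone (4R,6R)-6-[(1S,5R)-5-hydroxy-4-methyl-2-oxocyclohex-3-en-1-yl]-2-methylhept-2-en-4-yl acetate F6.
- Ac2O/pyridine gives the acetoxy enone (4R,6R)-6-[(1S,5R)-5-acetoxy-4-methyl-2-oxocyclohex-3-en-1-yl]-2-methylhept-2-en-4-yl acetate F7.
- NaBH4/CeCl3·7H2O (MeOH, −78 °C, axial hydride delivery, hydroxyl trans to the side chain) gives the hydroxy acetate (4R,6R)-6-[(1S,2S,5R)-5-acetoxy-2-hydroxy-4-methylcyclohex-3-en-1-yl]-2-methylhept-2-en-4-yl acetate F8.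
- Esterification of F8 gives 14. The acylating agent is the mixed anhydride (2Z)-2-methylbut-2-enoic 2,4,6-trichlorobenzoic anhydride F9, made beforehand from 12, 2,4,6-trichlorobenzoyl chloride and Et3N in toluene. It is used at 75 °C without DMAP to keep the Z geometry.

**Further compounds**
F1 | step 1 | (3R)-7-hydroxy-3,7-dimethyl-6-(phenylselanyl)octanoic acid (both C6 epimers) | C[C@H](CCC([Se]c1ccccc1)C(C)(C)O)CC(=O)O
F2 | step 1 | (3R,5E)-7-hydroxy-3,7-dimethyloct-5-enoic acid | C[C@H](C/C=C/C(C)(C)O)CC(=O)O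
F3 | step 5 | (4R,6R)-6-[(1S)-4-hydroxy-4-methylcyclohex-2-en-1-yl]-2-methylhept-2-en-4-yl acetate (both carbinol epimers) | CC1(O)C=C[C@@H](CC1)[C@H](C)C[C@H](C=C(C)C)OC(C)=O
F4 | step 6 | endoperoxide of 10: 5-methyl-2,3-dioxabicyclo[2.2.2]oct-5-ene carrying the side chain at C7, with the O–O bridge across ring C1/C4 on the face opposite the side chain | CC1=C[C@H]2OO[C@@H]1C[C@H]2[C@H](C)C[C@H](C=C(C)C)OC(C)=O
F5 | step 6 | (4R,6R)-6-[(1S,2S,5R)-2,5-dihydroxy-4-methylcyclohex-3-en-1-yl]-2-methylhept-2-en-4-yl acetate | O[C@@H]1C=C(C)[C@H](O)C[C@H]1[C@H](C)C[C@H](C=C(C)C)OC(C)=O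
F6 | step 6 | (4R,6R)-6-[(1S,5R)-5-hydroxy-4-methyl-2-oxocyclohex-3-en-1-yl]-2-methylhept-2-en-4-yl acetate | O=C1C=C(C)[C@H](O)C[C@H]1[C@H](C)C[C@H](C=C(C)C)OC(C)=O
F7 | step 6 | (4R,6R)-6-[(1S,5R)-5-acetoxy-4-methyl-2-oxocyclohex-3-en-1-yl]-2-methylhept-2-en-4-yl acetate | O=C1C=C(C)[C@H](OC(C)=O)C[C@H]1[C@H](C)C[C@H](C=C(C)C)OC(C)=O
F8 | step 6 | (4R,6R)-6-[(1S,2S,5R)-5-acetoxy-2-hydroxy-4-methylcyclohex-3-en-1-yl]-2-methylhept-2-en-4-yl acetate | O[C@@H]1C=C(C)[C@H](OC(C)=O)C[C@H]1[C@H](C)C[C@H](C=C(C)C)OC(C)=O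
F9 | step 6 | (2Z)-2-methylbut-2-enoic 2,4,6-trichlorobenzoic anhydride | C/C=C(/C)C(=O)OC(=O)c1c(Cl)cc(Cl)cc1Cl
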